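(Its constants belong to no real substance; no experiment stands behind them.)

The easy step is to ask where each Z goes, since it can meet G or another Z.

G 2.0 mM; Z 5.00 mM (fed, over 2.0 min); time 1.5 h

    G + Z → L + D (k1 = 3.5 M⁻¹ s⁻¹)
    L → E (k2 = 0.0056 s⁻¹)
    2 Z → Z2 (k3 = 7.8 M⁻¹ s⁻¹)
    L → J (k4 = 0.038 s⁻¹)

- the state of affairs at 1.5 h: stopped, and by what, or still going (Z has run out first / it is still moving / all of G has reacted)
- conversion of G at 1.5 h
- amount of E at 1.5 h, in percent of the G charged

- two of one species on the left: rate k times its square, two consumed each time
- the reaction counts as stopped when no species that holds the G changes by six tenths of a point or more over the second half of the time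
- run time (flask): 1.5 h

At any moment, c_G falls at the first step's constant times c_G times c_Z, while dimerisation removes Z at double its constant times c_Z squared. Dividing the two, ln c_G drops by a fixed ratio of the constants, the selectivity factor s = 0.224, for each unit of a clock N, the time integral of c_Z times double the dimerisation constant.

By hand, c_Z climbs during the feed to the plateau where feed balances dimerisation, 1.63 mM. The clock then reads 2.37 at the end of the feed, ln(2) being the cost of the climb. Afterwards, Z decays by both routes, dimerisation leading while c_Z stands above s·c_G, which is 0.224 mM with c_G at half its charge and so lies below the plateau. With c_G at half its charge, the tail adds the logarithm of one plus plateau over s·c_G, 2.11. Conversion comes to 63.4%.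

Z fades within about 4.76 min, short against 1.5 h, so Z should stop the flask with G left. L lives 0.382 min, and E takes 12.8% of it, giving 8.14%.

Two settings can be turned. More Z lengthens both parts of the clock, while more G shortens the tail and so lowers the conversion, which makes Z the stronger setting by hand.

The forecast said Z has run out first, 61% and 7.8%, holding that “Z is used up within minutes”.

The flask gives Z has run out first, 61.5% and 7.90%, with Z at 0% and G at 38% of charge, and the settings rank Z (5.6 points), then G (3.3 points).

At 0.0333 h, with G at 61.8% and Z at 29.6% of their charges, s gives the flask's loss of Z to G as 0.187 of its loss to dimerisation. By 1.50 h, 3.77 mM of Z stands in the dimer against 1.23 mM of D.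

In the neighbour flask with 0.50 mM of G, the same feed clock and a longer tail give N = 5.77 and a conversion of 72.5%. The simulation of that neighbour flask gives 74.3%.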